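Its constants were chosen freely; no experiment stands behind them.

The free catalyst turns the substrate into intermediate while dying by a first-order step of its own.

    reagent + second catalyst + intermediate → second catalyst + product (k1 = 1.1 M⁻² s⁻¹, Ea1 = 52.0 kJ mol⁻¹)
    free catalyst → spent catalyst (k2 = 2.2 × 10⁻⁵ s⁻¹, Ea2 = 103 kJ mol⁻¹)
    gas ⇌ reagent, rate k3*(csat - [reagent]) (k3 = 0.0037 s⁻¹, csat = 31 mM)
    substrate + free catalyst → free catalyst + intermediate (k4 = 3.1 × 10⁻⁴ M⁻¹ s⁻¹, Ea4 = 68.0 kJ mol⁻¹)
    (constants at 70 °C)

common to all: substrate 0.27 M; gas 31 mM (held); free catalyst 54 mM; second catalyst 6.2 mM; time 40 h
- oak: temperature 45 °C
- alder: temperature 95 °C
- maple: temperature 70 °C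

- at the start none of reagent is dissolved
- all constants are for 70 °C and move with temperature by the activation energies

1. the flask with the highest amount of product, in percent of the substrate charged ("all alike" if they lie within 1.5 percentage points) (oak / alder / maple / all alike)
2. final product, as a percentage of the substrate charged, in oak
3. final product, as a percentage of the substrate charged, in alder
4. final product, as a percentage of the substrate charged, in maple

Divide the two rates. The substrate falls pseudo-first-order in proportion to the free catalyst, and the free catalyst falls in proportion to itself, so in the quotient time drops out. Each portion of free catalyst lost takes the same step off the logarithm of the substrate. In maple the whole charge is worth 0.761: the constant of substrate turnover times the free catalyst charged, divided by the constant of catalyst death, is the catalyst budget.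

Two extreme flasks can be solved in the head. If the free catalyst in maple never died, the logarithm would fall by 2.41 in the given time, a conversion of 91.0%. If it died to the last, the whole budget would be used, a conversion of 53.3%. The real maple uses the budget in proportion to the catalyst lost, a fraction of 95.8%, so it lies below both, at 51.8%, close to the second extreme.

Temperature moves the budget by the difference of activation energies, 35.0 kJ mol⁻¹, and heat shrinks it. Oak holds a budget of 2.00 but loses a fraction of 16.9%, which gives 28.7%. Alder holds 0.331 and loses a fraction of >99.9%, which gives 28.2%. My reckoning therefore puts maple ahead of oak and alder; it gives conversion, and product is conversion less whatever intermediate still stands.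

The forecast names maple, with 25.5% in oak, 28.2% in alder and 51.6% in maple, and says of alder: “The catalyst dies quickly.”

The simulation gives 51.6% in maple, ahead of 25.4% in oak and 28.2% in alder. Conversion of substrate at the end is 28.7% in oak, 28.2% in alder and 51.8% in maple. At 40.0 h, oak still holds 3.25% of the substrate charged as intermediate.

Alder falls short through the death of the free catalyst: with that step taken away, its product reaches >99.9% instead of 28.2%. With free catalyst at 0%, alder has used its whole budget of 0.331. The budget grows with the charge, so the neighbour of maple charged with 0.14 M of free catalyst has 1.97, and the fraction lost in maple makes that a conversion of 84.9%. That neighbour ends with 84.7% product and 15% of the substrate left.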